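## The problem

The target 17 is 3,4,7-tribromo-2-chloro-1H-indole: a benzo-fused pyrrole in which C2 carries chlorine, C3, C4 and C7 carry bromine, and only C5 and C6 keep hydrogen. There is no stereocentre, so nothing has to be set or relayed; the whole difficulty is positional. The pyrrole-ring halogens follow the innate reactivity of indole (C3 by electrophilic substitution, C2 by deprotonation of an N-sulfonylindole). C4 and C7 are the benzo positions that electrophilic bromination of an indole does not reach, so they must be bought on a benzene building block or made together with the ring. The sensitive points are the N–H 2-haloindole unit, which acid protonates at C3 and then hydrolyses or oligomerises, and the aryl C–Br bonds, which do not tolerate alkyllithium reagents, dissolving metals or long exposure to zerovalent palladium. Palladium chemistry therefore has to come before any benzo bromine exists, and only amide bases may be used afterwards. The enabling feature is that C4 and C7 stand para to each other across the benzene ring and flank the unsubstituted C5–C6 bond. These are the two radical carbons and the new bond of a 1,4-didehydroarene formed from a pyrrole with ethynyl groups on C2 and C3, so a bromine-atom donor could deliver the benzene ring and both benzo C–Br bonds in one operation.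

## Retrosynthesis

**C3–Br (17 ⇒ 16).** The last bond cut is C3–Br. In the N–H indole 16, C3 is the enamine carbon and the only free position of the pyrrole ring, so an electrophilic bromine source has one place to go. Ending instead with C2–Cl would require electrophilic chlorination of a 3-bromoindole, which passes through 3-haloindolenines and scrambles halogen. The precursor is one halogen poorer; the forward step must stop at monobromination and leave the deactivated benzo ring alone.

**N–H (16 ⇒ 15).** The N–H of 16 is traced back to the N-tosyl compound 15, the N–S bond being cleaved in the forward direction. The sulfonyl group is needed earlier as a heat-stable nitrogen substituent and as the director of C2 metalation. Taking it off before the C3 bromination keeps the final electrophilic step on the most nucleophilic substrate. The cleavage must be nucleophilic, not reductive, to spare three carbon–halogen bonds.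

**C2–Cl (15 ⇒ 13).** C2–Cl is cut through the 2-lithio species 14. C2 cannot be chlorinated electrophilically while C3 is free, but its C–H is the most acidic one of an N-sulfonylindole, so a lithium amide followed by a positive-chlorine donor places chlorine there only. The precursor 13 carries just the two benzo bromines. The forward step must deprotonate without halogen–metal exchange, hence an amide base.

**C5–C6, C4–Br and C7–Br (13 ⇒ 10 + 11).** This is the strategic cut: the benzene ring of 13 is opened between C5 and C6 and both benzo bromines are removed, giving 2,3-diethynyl-1-tosylpyrrole 10 and two molecules of bromotrichloromethane 11, with diradical 12 as the link. Cycloaddition cuts of the benzene ring end at a non-aromatic oxidation level, and classical indole syntheses buy the bromines on a benzene ring. This cut removes a ring and two C–halogen bonds at once and leaves a halogen-free pyrrole with two identical two-carbon arms. Thermal cycloaromatisation of a pyrrole-fused enediyne with bromine-atom capture is proposed as new. The forward reaction must cyclise faster than the enediyne polymerises and capture bromine faster than the diradical reopens or finds another partner.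

**C–Si (10 ⇒ 9).** The two terminal alkynes are masked as trimethylsilyl alkynes in 9. Free 1,2-diethynylarenes polymerise when concentrated, so the silyl groups are carried until just before the key step. The unmasking must not touch the N-sulfonyl group.

**Two C(sp2)–C(sp) bonds (9 ⇒ 6 + 7).** Both alkynyl arms are cut from the pyrrole, leading to the dihalide 6 and two molecules of trimethylsilylacetylene 7, with the monoalkyne 8 between them. Sonogashira coupling is the obvious choice against stepwise alkyne constructions from aldehydes, which would need two carbonyl groups on an electron-rich ring. The precursor is a simple dihalopyrrole; the forward reaction must also engage the less reactive C3–Br bond.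

**C2–I (6 ⇒ 4).** The C2–I bond is cut through the 2-lithio species 5. The C2–H of 4 lies between the sulfonylated nitrogen and the bromine and is the kinetically most acidic site, whereas electrophilic iodination would not distinguish C2 from C5. The precursor is a monohalide. The anion must be captured by a fast iodine electrophile before it isomerises.

**N–S (4 ⇒ 1 + 2).** Finally the tosyl group is cut back to p-toluenesulfonyl chloride 2 and the commercial silylpyrrole 1, via free 3-bromopyrrole 3. Compound 1 already has the β-bromine, but its bulky silyl group blocks C2 and cannot direct metalation. The tosyl group supplies the director for the C2 metalations and a nitrogen substituent that survives strong heating. The labile 3 must be sulfonylated without isolation.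

## Roads not taken

**Alternative 1:** The cut is N1–C7a, with C2–C3 made beforehand by condensation. Knoevenagel condensation of 2,5-dibromobenzaldehyde A1 with ethyl azidoacetate A2 would give the azidoacrylate A3. Thermolysis of A3 would generate a vinyl nitrene that inserts into the only free ortho C–H bond, giving ethyl 4,7-dibromo-1H-indole-2-carboxylate A4 (Hemetsberger–Knittel synthesis).
- Merits: both benzo bromines are bought in place, the second ortho position is blocked so the closure is unambiguous, and the reaction type is thoroughly established.
- Weak points: A4 has an ester at C2 where the target has chlorine. Removing it means saponification and a hot decarboxylation in the presence of two aryl bromides, then N-sulfonylation to reach 13, after which the same three closing steps follow. That is about eight steps, and the azide thermolysis is a safety burden on scale.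
- Comparison: in reliability of the ring-forming step this road is clearly better, and in length it is equal. The chosen plan sets against it that the benzene ring and both benzo C–Br bonds form in one step from a halogen-free pyrrole, that 13 arrives with C2–H and the directing sulfonyl group already present, and that no group is installed only to be removed.

**Alternative 2:** The cuts are C3a–C4 and C7–C7a. 2,5-Dibromothiophene 1,1-dioxide A5 would serve as an electron-poor diene toward the enecarbamate double bond of tert-butyl 2,3-dihydro-1H-pyrrole-1-carboxylate A6 in a Diels–Alder reaction. The bridged adduct would lose its sulfone bridge cheletropically to give the racemic cis-fused dibromotetrahydroindole A7.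
- Merits: the route is convergent, the diene is symmetric so there is no regiochemical question, and the electron-poor diene matches the electron-rich alkene. Cycloaddition–extrusion of thiophene dioxides is a known reaction type, so this key step stands closer to precedent than the chosen one.
- Weak points: A7 is four hydrogens short of an indole, so two dehydrogenations are needed, and two stereocentres are made only to be destroyed. At the temperatures of extrusion and oxidation a 1,5-hydrogen shift in the cyclohexadiene would turn a vinylic C–Br into an allylic one that can leave as HBr, so a bromine may be lost on aromatisation. A5 needs a powerful oxygen-transfer oxidation for its preparation. After aromatisation, C2 chlorination, carbamate removal and C3 bromination remain, about eight steps in all.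
- Comparison: length is similar and the key step is better precedented. The chosen plan sets against it that the ring is formed directly at the aromatic level, that the bromines are attached to sp2 radical centres with no elimination pathway, and that no redox adjustment is needed.

**Alternative 3:** The cuts are C3a–C7a, C4–C5 and C6–C7. A [2+2+2] cyclotrimerisation catalysed by Cp*RuCl(cod), joining the tethered diyne A8 (a bromoynamide and a bromoalkyne) with acetylene A9, would close both rings and give 4,7-dibromo-1-tosylindoline A10.
- Merits: three C–C bonds and two rings form in one catalytic step, the bromine positions are fixed by the alkyne termini, and haloalkynes are known partners in ruthenium cyclotrimerisation. A10 already carries the tosyl group, so one dehydrogenation would lead to 13 and the same endgame.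
- Weak points: A8 needs about four steps (sulfonamide formation, N-alkynylation, two terminal brominations). Its bromoynamide end is polarised and hydrolytically labile and offers the metal a C–Br bond next to nitrogen for oxidative addition. Gaseous A9 invites homotrimerisation, and dehydrogenation of an electron-poor, peri-hindered N-sulfonylindoline is not trivial. The total is about nine steps.
- Comparison: the key step is catalytic and, for the haloalkyne part, nearer to precedent than the chosen one, and the endgame is the same. The chosen plan sets against it a sequence one step shorter, a precursor made by routine lithiation and cross-coupling, and a benzene ring that needs no later oxidation.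

Key step: step 5

Remark: compounds 1, 2, 7 and 11 are taken as purchasable, and 17 has no stereocentre, so no configuration has to be assigned or controlled. Step 3 consumes two molecules of 7 and step 5 consumes two molecules of 11 for each molecule of substrate.

## Route

Step 1
Reactants: 1 3-bromo-1-(triisopropylsilyl)-1H-pyrrole + 2 p-toluenesulfonyl chloride
Product: 4 3-bromo-1-tosyl-1H-pyrrole, via 3-bromo-1H-pyrrole 3 (not isolated)
Conditions: Bu4NF, THF, 0 °C; then CH2Cl2, 50% aq NaOH, 2, 0 °C → rt
Reagents that add atoms: none
Why: Fluoride cleaves the N–Si bond, and the acid- and air-sensitive 3 is N-sulfonylated in the same flask under phase-transfer conditions, the tetrabutylammonium ion left from the first stage carrying the pyrrolide into the organic phase.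

Step 2
Reactants: 4 3-bromo-1-tosyl-1H-pyrrole
Product: 6 3-bromo-2-iodo-1-tosyl-1H-pyrrole, via 3-bromo-2-lithio-1-tosylpyrrole 5 (not isolated)
Conditions: LiN(i-Pr)2, THF, −78 °C, 15 min; then I2, THF, −78 °C
Reagents that add atoms: iodine, II
Why: Directed metalation removes the C2–H that lies between the sulfonylated nitrogen and the bromine, and an amide base does not exchange the C–Br bond. Iodine is a fast electrophile and should capture 5 before it can isomerise to the 5-lithio species.

Step 3
Reactants: 6 3-bromo-2-iodo-1-tosyl-1H-pyrrole + 7 trimethylsilylacetylene
Product: 9 1-tosyl-2,3-bis[(trimethylsilyl)ethynyl]-1H-pyrrole, via 3-bromo-1-tosyl-2-[(trimethylsilyl)ethynyl]pyrrole 8 (not isolated)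
Conditions: 7 (2.5 equiv in all), PdCl2(PhCN)2 (3 mol %), [(t-Bu)3PH]BF4 (6 mol %), CuI (2 mol %), HN(i-Pr)2, dioxane, rt then 50 °C
Reagents that add atoms: trimethylsilylacetylene, C[Si](C)(C)C#C
Why: Double Sonogashira coupling that consumes two molecules of 7: zerovalent palladium inserts into the C–I bond at room temperature and the first molecule of 7 gives 8. The electron-rich tri-tert-butylphosphine ligand should then let the C3–Br bond of 8 couple with the second molecule of 7 on mild warming, so both alkynes go on in one flask.

Step 4
Reactants: 9 1-tosyl-2,3-bis[(trimethylsilyl)ethynyl]-1H-pyrrole
Product: 10 2,3-diethynyl-1-tosyl-1H-pyrrole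
Conditions: K2CO3 (0.2 equiv), MeOH/THF, 0 °C, 20 min
Reagents that add atoms: none
Why: Methoxide-catalysed protodesilylation of alkynylsilanes is fast at 0 °C and should outrun methanolysis of the N-sulfonyl group; 10 is kept cold in solution and used at once.

Step 5
Reactants: 10 2,3-diethynyl-1-tosyl-1H-pyrrole + 11 bromotrichloromethane (as solvent)
Product: 13 4,7-dibromo-1-tosyl-1H-indole, via 1-tosylindole-4,7-diyl diradical 12 (not isolated)
Conditions: degassed BrCCl3 (filtered through basic Al2O3; 0.005 M in 10, two molecules consumed per molecule of 10), sealed tube, 190 °C, dark
Reagents that add atoms: bromotrichloromethane, BrC(Cl)(Cl)Cl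
Why: Proposed new method: on heating, the in-plane π orbitals of the two terminal alkyne carbons of 10 bond to each other (C5–C6 of the indole), and the gain of the benzene sextet gives the σ,σ-diradical 12 with its unpaired electrons on the two former internal alkyne carbons, C4 and C7. Each of the two aryl radicals then takes a bromine atom from a molecule of 11, whose C–Br bond is much weaker than the aryl–Br bond that forms, so two molecules of 11 are consumed per molecule of 10 and the two CCl3 radicals end as hexachloroethane. The closest known reaction type is the thermal Bergman cyclisation of arene- and heteroarene-fused enediynes with hydrogen-atom donors, together with chlorine-atom capture of the parent 1,4-didehydrobenzene in CCl4; bromine-atom capture on a pyrrole-fused enediyne has not been shown. The benzene ring closes in the C1–C6 (Bergman) mode of the hex-3-ene-1,5-diyne unit, since the competing C1–C5 closure to a fulvene diradical is favoured only by bulky or radical-stabilising alkyne termini, which 10 lacks. No stereocentre is formed. The bromine positions are fixed by the mechanism, because radical character appears only at the carbons bonded to the pyrrole ring. Bromine capture must beat ring opening of 12 and attack of the C7 radical on the tolyl ring, which neat 11 as solvent should secure, and chain addition of CCl3 radicals to the terminal alkynes must stay slow, which millimolar substrate concentration, exclusion of oxygen and light, and a tosyl group without weak C–H bonds near the radical centres should secure. Because the pyrrole C2=C3 bond holds the alkynes further apart than a benzene bond does, a temperature near 190 °C is expected to be necessary.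

Step 6
Reactants: 13 4,7-dibromo-1-tosyl-1H-indole
Product: 15 4,7-dibromo-2-chloro-1-tosyl-1H-indole, via 4,7-dibromo-2-lithio-1-tosylindole 14 (not isolated)
Conditions: LiN(i-Pr)2, THF, −78 °C, 30 min; then C2Cl6, −78 °C → rt
Reagents that add atoms: hexachloroethane, ClC(Cl)(Cl)C(Cl)(Cl)Cl
Why: Directed lithiation of an N-sulfonylindole at C2, its most acidic C–H, followed by electrophilic chlorination with hexachloroethane, which passes on a positive chlorine and collapses to tetrachloroethene and LiCl. The amide base is not expected to exchange the aryl bromides.

Step 7
Reactants: 15 4,7-dibromo-2-chloro-1-tosyl-1H-indole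
Product: 16 4,7-dibromo-2-chloro-1H-indole
Conditions: Bu4NF, THF, 50 °C; pH 7 buffer work-up
Reagents that add atoms: none
Why: Nucleophilic desulfonylation: fluoride attacks sulfur, the trihaloindolide is a good leaving group and the peri C7–Br strains the N–S bond, so cleavage should be easy without any reductant. The neutral work-up protects the acid-sensitive 2-chloroindole, which is carried straight on.

Step 8
Reactants: 16 4,7-dibromo-2-chloro-1H-indole
Product: 17 3,4,7-tribromo-2-chloro-1H-indole
Conditions: NBS (1.0 equiv), DMF, 0 °C, dark
Reagents that add atoms: N-bromosuccinimide, O=C1CCC(=O)N1Br
Why: Electrophilic aromatic substitution at C3, the enamine carbon and the only free position of the pyrrole ring; the benzo ring carries two deactivating bromines. One equivalent at 0 °C should avoid 3,3-dibromination.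

## Compound list

1 | 3-bromo-1-(triisopropylsilyl)-1H-pyrrole | CC(C)[Si](C(C)C)(C(C)C)n1ccc(Br)c1 | starting material
2 | p-toluenesulfonyl chloride | Cc1ccc(cc1)S(Cl)(=O)=O | starting material
3 | 3-bromo-1H-pyrrole (not isolated) | Brc1cc[nH]c1 | intermediate
4 | 3-bromo-1-tosyl-1H-pyrrole | Cc1ccc(cc1)S(=O)(=O)n1ccc(Br)c1 | intermediate
5 | 3-bromo-2-lithio-1-tosyl-1H-pyrrole (not isolated) | [Li]c1c(Br)ccn1S(=O)(=O)c1ccc(C)cc1 | intermediate
6 | 3-bromo-2-iodo-1-tosyl-1H-pyrrole | Cc1ccc(cc1)S(=O)(=O)n1ccc(Br)c1I | intermediate
7 | trimethylsilylacetylene | C[Si](C)(C)C#C | starting material
8 | 3-bromo-1-tosyl-2-[(trimethylsilyl)ethynyl]-1H-pyrrole (not isolated) | Cc1ccc(cc1)S(=O)(=O)n1ccc(Br)c1C#C[Si](C)(C)C | intermediate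
9 | 1-tosyl-2,3-bis[(trimethylsilyl)ethynyl]-1H-pyrrole | Cc1ccc(cc1)S(=O)(=O)n1ccc(C#C[Si](C)(C)C)c1C#C[Si](C)(C)C | intermediate
10 | 2,3-diethynyl-1-tosyl-1H-pyrrole | Cc1ccc(cc1)S(=O)(=O)n1ccc(C#C)c1C#C | intermediate
11 | bromotrichloromethane | BrC(Cl)(Cl)Cl | starting material
12 | 1-tosylindole-4,7-diyl diradical (not isolated) | Cc1ccc(cc1)S(=O)(=O)n1ccc2[c]cc[c]c12 | intermediate
13 | 4,7-dibromo-1-tosyl-1H-indole | Cc1ccc(cc1)S(=O)(=O)n1ccc2c(Br)ccc(Br)c21 | intermediate
14 | 4,7-dibromo-2-lithio-1-tosyl-1H-indole (not isolated) | [Li]c1cc2c(Br)ccc(Br)c2n1S(=O)(=O)c1ccc(C)cc1 | intermediate
15 | 4,7-dibromo-2-chloro-1-tosyl-1H-indole | Cc1ccc(cc1)S(=O)(=O)n1c(Cl)cc2c(Br)ccc(Br)c21 | intermediate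
16 | 4,7-dibromo-2-chloro-1H-indole | Clc1cc2c(Br)ccc(Br)c2[nH]1 | intermediate
17 | 3,4,7-tribromo-2-chloro-1H-indole | Clc1[nH]c2c(Br)ccc(Br)c2c1Br | target

## Step count and risks

Total step count: 8. Longest linear sequence: 8 steps, from 1 to 17.

**Step 5 (key step, proposed new method).** Three processes are most likely to go wrong.
- The cyclisation may be slower than thermal polymerisation of the diyne, because the five-membered ring splays the alkynes apart.
- The CCl3 radicals released by the product-forming step may start chain addition of the solvent across the terminal alkynes.
- Halogen capture may be incomplete, with hydrogen uptake or intramolecular arylation of the tolyl ring competing.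

The fallback uses known chemistry and gives up the cycloaromatisation. It sets out from p-toluenesulfonyl chloride 2 and purchased 1,4-dibromo-2-nitrobenzene F1. Bartoli indole synthesis on F1 (CH2=CHMgBr, 3 equiv, THF, −40 °C) should give 4,7-dibromo-1H-indole F2, the ortho bromine steering the sigmatropic shift to the free ortho carbon. N-Sulfonylation of F2 with NaH and 2 in DMF comes back to the route at 13, and steps 6 to 8 follow unchanged.

**Step 2.** The kinetic 2-lithio species 5 may isomerise to the more stable 5-lithio isomer before iodine captures it. That would place the two alkynes in a 2,4-relationship that cannot cyclise. The fallback sets out from 4 and traps the anion as it forms: LiN(i-Pr)2 is added to 4 in the presence of Me3SiCl at −78 °C, which should give 3-bromo-1-tosyl-2-(trimethylsilyl)-1H-pyrrole F3. Ipso-iododesilylation of F3 with ICl in CH2Cl2 at 0 °C comes back to the route at 6.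

**Step 3.** The coupling may stall after the first alkyne because oxidative addition into the flanked C3–Br bond is slow, while CuI-mediated oxidative dimerisation of 7 (Glaser coupling) uses up the alkyne. The fallback sets out from 8, isolated after the room-temperature stage, and changes the coupling manifold: Stille coupling with tributyl[(trimethylsilyl)ethynyl]stannane and Pd(PPh3)4 in toluene at 100 °C, with no copper acetylide involved, comes back to the route at 9. This fallback makes no new compound (F0).

**Step 6.** Deprotonation next to a ring bromine may compete with C2 lithiation, leading to bromine migration or aryne formation. The following step also has to handle the acid-labile N–H 2-chloroindole 16. The fallback sets out from 13 and changes the order of events. Bromination with Br2 in CH2Cl2 should give 3,4,7-tribromo-1-tosyl-1H-indole F4, whose C2–H now lies between the sulfonylated nitrogen and a bromine and is more acidic still. LiN(i-Pr)2 and then C2Cl6 should give 3,4,7-tribromo-2-chloro-1-tosyl-1H-indole F5, and Bu4NF in THF removes the sulfonyl group last, coming back to the route at the target 17 without passing through 16.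

## Further compounds

F1 | step 5 | 1,4-dibromo-2-nitrobenzene (purchased) | O=[N+]([O-])c1cc(Br)ccc1Br
F2 | step 5 | 4,7-dibromo-1H-indole | Brc1ccc(Br)c2[nH]ccc12
F3 | step 2 | 3-bromo-1-tosyl-2-(trimethylsilyl)-1H-pyrrole | Cc1ccc(cc1)S(=O)(=O)n1ccc(Br)c1[Si](C)(C)C
F0 | step 3 | none | none
F4 | step 6 | 3,4,7-tribromo-1-tosyl-1H-indole | Cc1ccc(cc1)S(=O)(=O)n1cc(Br)c2c(Br)ccc(Br)c21
F5 | step 6 | 3,4,7-tribromo-2-chloro-1-tosyl-1H-indole | Cc1ccc(cc1)S(=O)(=O)n1c(Cl)c(Br)c2c(Br)ccc(Br)c21
A1 | alternative 1 | 2,5-dibromobenzaldehyde | O=Cc1cc(Br)ccc1Br
A2 | alternative 1 | ethyl azidoacetate | CCOC(=O)CN=[N+]=[N-]
A3 | alternative 1 | ethyl (Z)-2-azido-3-(2,5-dibromophenyl)acrylate | CCOC(=O)/C(N=[N+]=[N-])=C/c1cc(Br)ccc1Br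
A4 | alternative 1 | ethyl 4,7-dibromo-1H-indole-2-carboxylate | CCOC(=O)c1cc2c(Br)ccc(Br)c2[nH]1
A5 | alternative 2 | 2,5-dibromothiophene 1,1-dioxide | O=S1(=O)C(Br)=CC=C1Br
A6 | alternative 2 | tert-butyl 2,3-dihydro-1H-pyrrole-1-carboxylate | CC(C)(C)OC(=O)N1CCC=C1
A7 | alternative 2 | tert-butyl cis-4,7-dibromo-2,3,3a,7a-tetrahydro-1H-indole-1-carboxylate (racemic, one enantiomer drawn) | CC(C)(C)OC(=O)N1CC[C@H]2C(Br)=CC=C(Br)[C@@H]12
A8 | alternative 3 | N-(bromoethynyl)-N-(4-bromobut-3-yn-1-yl)-4-methylbenzenesulfonamide | Cc1ccc(cc1)S(=O)(=O)N(C#CBr)CCC#CBr
A9 | alternative 3 | acetylene | C#C
A10 | alternative 3 | 4,7-dibromo-1-tosylindoline | Cc1ccc(cc1)S(=O)(=O)N1CCc2c(Br)ccc(Br)c21
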